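Treat the flask as a one-step world: substrate goes to target by one first-order law with one constant k, the pseudo-first-order rule for reagent in excess.

- north: substrate 0.10 M; reagent 0.50 M; free catalyst 0.50 mM; the very flask that is asked about, followed so far
- flask: substrate 0.10 M; reagent 0.500 M; free catalyst 0.50 mM
north run (percent of the substrate charged)

| time / s | target / % | substrate / % |
|---|---|---|
| 10.0 | 14.9 | 85.6 |
| 12.0 | 17.2 | 81.4 |
| 25.0 | 33.4 | 66.1 |
| 40.0 | 48.4 | 51.6 |

(readings scatter by 0.5 percentage points)
- no earlier run changes the charge of reagent; that part of a forecast is a guess
- apparent order in reagent when 50 % of the substrate are converted (percent change of the rate of making target for one percent more reagent charged)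

Take the last north reading, 51.6 % of the substrate left at 40.0 s. It gives k = 0.0165 s⁻¹, and the one-step time, the natural log of 2 over k, which is the time this law needs for 50 % conversion, is 0.698 min.

Now go round again and test the excess. Assuming one reagent per substrate, 50 % conversion costs 10.0 % of the reagent charge, so the reagent is not constant. If the rate followed [reagent] to the first power, k averaged up to that point would sag by about 5.00 %, and the earliest reading should give a larger k. It gives 0.0155 s⁻¹, the opposite way. But that reading rests on a loss of 14 percentage points with a scatter of 0.5 points, so the rule reaches its border here: a sag of this size barely shows. No run changes the reagent charge, so commit, as a guess, to an order below 0.5.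

The forecast says 0.3: “This favours a low order”.

The flask gives 0.054 and reaches 50 % conversion at 0.689 min, beside the one-step time of 0.698 min.

    catalyst intermediate B → catalyst intermediate C (k = 64.8 s⁻¹)
    2 catalyst intermediate A ⇌ resting dimer, settled at all times (K = 825 M⁻¹)
    reagent + free catalyst → catalyst intermediate A (k = 63.4 M⁻¹ s⁻¹)
    catalyst intermediate C → released group + catalyst intermediate D (k = 34.3 s⁻¹)
    catalyst intermediate D → free catalyst + target (k = 247 s⁻¹)
    substrate + catalyst intermediate A ⇌ catalyst intermediate B (K = 2.80 M⁻¹, k = 91.7 M⁻¹ s⁻¹)

Carry the one-step time to the simulated flask with twice the free catalyst. With rate proportional to catalyst, it predicts 0.349 min for 50 % conversion, but that flask takes 0.405 min, which is longer. Part of the gap comes from the pairing of catalyst intermediate A to resting dimer: with that pairing removed from the asked flask, the apparent order in free catalyst at 50 % conversion rises from 0.78 to 1.0.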